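**Plan**
1. Retrosynthetic cuts, in order: the six O–CH3 bonds; the two C5–O bonds; O1–C2 and C2–C3 of both rings C; the two C4–C4a acyl bonds; last the C8–C8' biaryl bond. This leaves 3,4-dimethoxyphenol, 4-methoxyphenylacetic acid and a one-carbon acetal.
2. Forward order: the two rings A are joined first (lithiation between two flanking oxygens, oxidative homocoupling). Ring B arrives with the arylacetyl groups, both rings C close together, the C5 oxygens follow, and the phenols are freed last.
3. Enabling feature: in each half C5–H lies peri to the C4 carbonyl oxygen of ring C, so O=C4–C4a–C5 can hold a metal in a five-membered chelate. It is also the only C–H left on ring A.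
4. While C5 is bare, the oxygen on C8a is the only phenol ortho to the ketone, so ring C can close only in the 8,8'-linked sense.
5. Stereochemistry: there is no stereocentre. The tetra-ortho-substituted 8,8' axis forms without control and is carried as the racemate.

Key step: step 6

Remark: the target string gives no descriptor for the 8,8' axis, so racemic material is taken as the goal.

**Step 1**
Reactants: 1 3,4-dimethoxyphenol
Product: 2 1,2-dimethoxy-4-(methoxymethoxy)benzene
Conditions: MOMCl, iPr2NEt, CH2Cl2, 0 °C to rt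
Reagents that add atoms: chloromethyl methyl ether (MOMCl), COCCl
Why: Williamson-type O-alkylation of the phenol with the reactive chloromethyl ether installs an acetal that is inert to butyllithium and is the stronger of the two ortho-directing groups needed next.

**Step 2**
Reactants: 2 1,2-dimethoxy-4-(methoxymethoxy)benzene (two molecules)
Product: 4 2,2',3,3'-tetramethoxy-6,6'-bis(methoxymethoxy)-1,1'-biphenyl, via aryllithium 3 (not isolated)
Conditions: n-BuLi, THF, 0 °C to rt; then anhydrous CuCl2, −78 °C to rt
Reagents that add atoms: none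
Why: Directed ortho-metalation removes the proton flanked by OMOM and OMe (cooperative 1,3-direction, as in 1,2,4-trimethoxybenzene), and oxidative homocoupling of the aryllithium by divalent copper is a standard entry to 2,2',6,6'-tetraalkoxybiphenyls.

**Step 3**
Reactants: 4 2,2',3,3'-tetramethoxy-6,6'-bis(methoxymethoxy)-1,1'-biphenyl
Product: 5 5,5',6,6'-tetramethoxy-[1,1'-biphenyl]-2,2'-diol
Conditions: HCl (cat.), MeOH, 50 °C
Reagents that add atoms: none
Why: Acid-catalysed acetal exchange (MOM cleavage) in a large excess of methanol frees both phenols and leaves the aryl methyl ethers untouched.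

**Step 4**
Reactants: 5 5,5',6,6'-tetramethoxy-[1,1'-biphenyl]-2,2'-diol; 6 4-methoxyphenylacetic acid (two equivalents)
Product: 7 1,1'-(2,2'-dihydroxy-5,5',6,6'-tetramethoxy-[1,1'-biphenyl]-3,3'-diyl)bis[2-(4-methoxyphenyl)ethan-1-one]
Conditions: BF3·OEt2 (solvent), 85 °C; then H2O
Reagents that add atoms: none
Why: Friedel–Crafts/Fries-type acylation of a phenol by an arylacetic acid in BF3·OEt2, the classical deoxybenzoin synthesis with water as the only co-product, goes to the one position ortho to the hydroxyl and para to a methoxy group, and no methoxy group stands ortho to the new ketone where boron chelation could cleave it.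

**Step 5**
Reactants: 7 the bis(deoxybenzoin) of step 4; 8 dimethylformamide dimethyl acetal (two equivalents or more)
Product: 10 6,6',7,7'-tetramethoxy-3,3'-bis(4-methoxyphenyl)-4H,4'H-[8,8'-bichromene]-4,4'-dione, via bis(enaminone) 9 (not isolated)
Conditions: toluene, 100 °C
Reagents that add atoms: none
Why: Condensation of the activated methylene with the formamide acetal, then addition–elimination of the ortho phenol on the enaminone with loss of dimethylamine, is the standard deoxybenzoin-to-isoflavone annulation, and the phenol next to the biaryl carbon is the only one present, which fixes the 8,8' linkage.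

**Step 6**
Reactants: 10 6,6',7,7'-tetramethoxy-3,3'-bis(4-methoxyphenyl)-4H,4'H-[8,8'-bichromene]-4,4'-dione
Product: 12 5,5'-dihydroxy-6,6',7,7'-tetramethoxy-3,3'-bis(4-methoxyphenyl)-4H,4'H-[8,8'-bichromene]-4,4'-dione, via bis(trifluoroacetate) 11 (not isolated)
Conditions: [RuCl2(p-cymene)]2 (cat.), PhI(OCOCF3)2 (added in portions), TFA/TFAA, 80 °C; then H2O, THF, rt
Reagents that add atoms: [bis(trifluoroacetoxy)iodo]benzene, O=C(OI(OC(=O)C(F)(F)F)c1ccccc1)C(F)(F)F
Why: The C4 carbonyl oxygen of each ring C binds the divalent ruthenium trifluoroacetate formed in TFA, and carboxylate-assisted concerted metalation–deprotonation of the peri C5–H gives a five-membered ruthenacycle (Ru, O, C4, C4a, C5). Oxidation of this metallacycle by PhI(OCOCF3)2 to tetravalent ruthenium and C–O reductive elimination give the aryl trifluoroacetate, whose electron-poor ester shields the new oxygen from further oxidation until water cleaves it on work-up. The reaction type is the ketone-directed, ruthenium-catalysed ortho C–H hydroxylation of aryl ketones, which is known for the C5–H of chromones and flavones. No ring closes and no stereocentre forms; the 8,8' axis stays racemic. Selectivity is needed against the 2'/6' C–H bonds of ring B and against C2–H: ring B could be reached only through a six-membered metallacycle from a twisted aryl group, C2–H lies out of reach of the carbonyl, and C5–H is the sole C–H on ring A. The two chromone halves stand nearly orthogonal about the axis and should react independently, while protonation of the pyranones in TFA lowers the tendency of rings A and B to be oxidised by the hypervalent iodine reagent.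

**Step 7**
Reactants: 12 5,5'-dihydroxy-6,6',7,7'-tetramethoxy-3,3'-bis(4-methoxyphenyl)-4H,4'H-[8,8'-bichromene]-4,4'-dione
Product: 13 5,5',6,6',7,7'-hexahydroxy-3,3'-bis(4-hydroxyphenyl)-4H,4'H-[8,8'-bichromene]-4,4'-dione (CNP0254964.0)
Conditions: BBr3 (excess), CH2Cl2, −78 °C to rt, argon; then H2O, 0 °C
Reagents that add atoms: none
Why: Boron tribromide ether cleavage (Lewis acid complexation, bromide attack on methyl) removes all six aryl methyl ethers at or below room temperature, where neither Wessely–Moser ring opening and reclosure of the 5-hydroxychromone nor dehydration of the 7,7'-diol to a dibenzofuran, both known from hot mineral acid, should set in, and exclusion of air protects the pyrogallol-type rings A.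

**Compound list**
1 | 3,4-dimethoxyphenol | COc1ccc(O)cc1OC | starting material
2 | 1,2-dimethoxy-4-(methoxymethoxy)benzene | COCOc1ccc(OC)c(OC)c1 | intermediate
3 | [2,3-dimethoxy-6-(methoxymethoxy)phenyl]lithium | [Li]c1c(OCOC)ccc(OC)c1OC | intermediate
4 | 2,2',3,3'-tetramethoxy-6,6'-bis(methoxymethoxy)-1,1'-biphenyl (racemic axis) | COCOc1ccc(OC)c(OC)c1-c1c(OCOC)ccc(OC)c1OC | intermediate
5 | 5,5',6,6'-tetramethoxy-[1,1'-biphenyl]-2,2'-diol (racemic axis) | COc1ccc(O)c(-c2c(O)ccc(OC)c2OC)c1OC | intermediate
6 | 4-methoxyphenylacetic acid | COc1ccc(CC(=O)O)cc1 | starting material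
7 | 1,1'-(2,2'-dihydroxy-5,5',6,6'-tetramethoxy-[1,1'-biphenyl]-3,3'-diyl)bis[2-(4-methoxyphenyl)ethan-1-one] | COc1ccc(CC(=O)c2cc(OC)c(OC)c(c2O)-c2c(O)c(cc(OC)c2OC)C(=O)Cc2ccc(OC)cc2)cc1 | intermediate
8 | dimethylformamide dimethyl acetal | COC(OC)N(C)C | starting material
9 | (2E,2'E)-1,1'-(2,2'-dihydroxy-5,5',6,6'-tetramethoxy-[1,1'-biphenyl]-3,3'-diyl)bis[3-(dimethylamino)-2-(4-methoxyphenyl)prop-2-en-1-one] (push–pull alkenes, drawn E, geometry labile) | COc1ccc(cc1)/C(=C\N(C)C)C(=O)c1cc(OC)c(OC)c(c1O)-c1c(O)c(cc(OC)c1OC)C(=O)/C(=C/N(C)C)c1ccc(OC)cc1 | intermediate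
10 | 6,6',7,7'-tetramethoxy-3,3'-bis(4-methoxyphenyl)-4H,4'H-[8,8'-bichromene]-4,4'-dione | O=c1c(-c2ccc(OC)cc2)coc2c(-c3c(OC)c(OC)cc4c(=O)c(-c5ccc(OC)cc5)coc34)c(OC)c(OC)cc12 | intermediate
11 | 6,6',7,7'-tetramethoxy-3,3'-bis(4-methoxyphenyl)-4,4'-dioxo-4H,4'H-[8,8'-bichromene]-5,5'-diyl bis(trifluoroacetate) | O=c1c(-c2ccc(OC)cc2)coc2c(-c3c(OC)c(OC)c(OC(=O)C(F)(F)F)c4c(=O)c(-c5ccc(OC)cc5)coc34)c(OC)c(OC)c(OC(=O)C(F)(F)F)c12 | intermediate
12 | 5,5'-dihydroxy-6,6',7,7'-tetramethoxy-3,3'-bis(4-methoxyphenyl)-4H,4'H-[8,8'-bichromene]-4,4'-dione | O=c1c(-c2ccc(OC)cc2)coc2c(-c3c(OC)c(OC)c(O)c4c(=O)c(-c5ccc(OC)cc5)coc34)c(OC)c(OC)c(O)c12 | intermediate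
13 | 5,5',6,6',7,7'-hexahydroxy-3,3'-bis(4-hydroxyphenyl)-4H,4'H-[8,8'-bichromene]-4,4'-dione | O=c1c(-c2ccc(O)cc2)coc2c(-c3c(O)c(O)c(O)c4c(=O)c(-c5ccc(O)cc5)coc34)c(O)c(O)c(O)c12 | target

Total step count: 7. Longest linear sequence: 7 steps (1 to 13).

**Steps most likely to fail**

1. **Step 6.**
   - Risk: metalation of a C5–H crowded by the 6-methoxy group may be slow. One-electron oxidation of the anisyl and dimethoxyaryl rings by the hypervalent iodine reagent could then overtake it, or conversion could stall after the first of the two hydroxylations.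
   - Fallback: it gives up the late oxygenation and carries the C5 oxygen as a methyl ether from the start. It sets out from acid 6 (used with acetal 8) and comes back to the route at target 13.
   - Commercial 3,4,5-trimethoxyphenol F1 replaces 1. It is dimerised ortho to its hydroxyl by iron-catalysed oxidative phenol coupling (FeCl3 cat., t-BuOOt-Bu, (CF3)2CHOH, rt) to 4,4',5,5',6,6'-hexamethoxy-[1,1'-biphenyl]-2,2'-diol F2.
   - Acylation with 6 in BF3·OEt2 at the last free ring position gives 1,1'-(2,2'-dihydroxy-4,4',5,5',6,6'-hexamethoxy-[1,1'-biphenyl]-3,3'-diyl)bis[2-(4-methoxyphenyl)ethan-1-one] F3. The temperature is kept as low as workable so that the methyl ether ortho to the ketone stays in place and only one phenol can cyclise.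
   - Acetal 8 in hot toluene closes both rings C to 5,5',6,6',7,7'-hexamethoxy-3,3'-bis(4-methoxyphenyl)-4H,4'H-[8,8'-bichromene]-4,4'-dione F4.
   - BBr3 as in step 7 then cleaves all eight methyl ethers to give 13.

2. **Step 2.**
   - Risk: two di-ortho-substituted aryl groups must meet on copper. Protonation or chlorination of the hindered arylcopper species may outrun C–C bond formation.
   - Fallback: it replaces the oxidative coupling of an organometallic by the reductive coupling of a halide. It sets out from 2 and comes back at 4.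
   - Aryllithium 3, made as before, is quenched with I2 to give 2-iodo-3,4-dimethoxy-1-(methoxymethoxy)benzene F5.
   - F5 is isolated, purified and dimerised in a classical Ullmann coupling (activated copper powder, DMF, 140 °C).

3. **Step 4.**
   - Risk: the 2,2'-biphenol may be tied up by boron as a cyclic chelate. The reaction could then stop at O-acylation or after the first C-acylation.
   - Fallback: it reverses the polarity of the arene. It sets out from 4 (bypassing 5) and acid 6, and comes back at 7.
   - Acid 6 is converted (1,1'-carbonyldiimidazole, MeNHOMe·HCl, CH2Cl2) into N-methoxy-N-methyl-2-(4-methoxyphenyl)acetamide F6.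
   - Biaryl 4 is metalated again, now ortho to each OMOM group (s-BuLi, TMEDA, THF, −78 °C), to 5,5'-dilithio-2,2',3,3'-tetramethoxy-6,6'-bis(methoxymethoxy)-1,1'-biphenyl F7.
   - Addition of F7 to F6 at low temperature and an aqueous quench give 1,1'-[5,5',6,6'-tetramethoxy-2,2'-bis(methoxymethoxy)-[1,1'-biphenyl]-3,3'-diyl]bis[2-(4-methoxyphenyl)ethan-1-one] F8.
   - HCl in MeOH, as in step 3, then unmasks F8 to 7.

**Further compounds**
F1 | step 6 | 3,4,5-trimethoxyphenol | COc1cc(O)cc(OC)c1OC
F2 | step 6 | 4,4',5,5',6,6'-hexamethoxy-[1,1'-biphenyl]-2,2'-diol | COc1cc(O)c(-c2c(O)cc(OC)c(OC)c2OC)c(OC)c1OC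
F3 | step 6 | 1,1'-(2,2'-dihydroxy-4,4',5,5',6,6'-hexamethoxy-[1,1'-biphenyl]-3,3'-diyl)bis[2-(4-methoxyphenyl)ethan-1-one] | COc1ccc(CC(=O)c2c(OC)c(OC)c(OC)c(c2O)-c2c(O)c(c(OC)c(OC)c2OC)C(=O)Cc2ccc(OC)cc2)cc1
F4 | step 6 | 5,5',6,6',7,7'-hexamethoxy-3,3'-bis(4-methoxyphenyl)-4H,4'H-[8,8'-bichromene]-4,4'-dione | O=c1c(-c2ccc(OC)cc2)coc2c(-c3c(OC)c(OC)c(OC)c4c(=O)c(-c5ccc(OC)cc5)coc34)c(OC)c(OC)c(OC)c12
F5 | step 2 | 2-iodo-3,4-dimethoxy-1-(methoxymethoxy)benzene | COCOc1ccc(OC)c(OC)c1I
F6 | step 4 | N-methoxy-N-methyl-2-(4-methoxyphenyl)acetamide | COc1ccc(CC(=O)N(C)OC)cc1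
F7 | step 4 | 5,5'-dilithio-2,2',3,3'-tetramethoxy-6,6'-bis(methoxymethoxy)-1,1'-biphenyl | [Li]c1cc(OC)c(OC)c(c1OCOC)-c1c(OCOC)c([Li])cc(OC)c1OC
F8 | step 4 | 1,1'-[5,5',6,6'-tetramethoxy-2,2'-bis(methoxymethoxy)-[1,1'-biphenyl]-3,3'-diyl]bis[2-(4-methoxyphenyl)ethan-1-one] | COCOc1c(C(=O)Cc2ccc(OC)cc2)cc(OC)c(OC)c1-c1c(OCOC)c(C(=O)Cc2ccc(OC)cc2)cc(OC)c1OC
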